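The arene is numbered C1 (side chain), C3 (OH), C5 (OMe) and C6 (OH). Without its C6 oxygen the ring is a 5-alkylresorcinol monomethyl ether, the aromatized form of a 5-substituted cyclohexane-1,3-dione; the C6 hydroxyl is added last by para-oxidation. The ring is therefore cut at C1–C6 and C4–C5. In one operation malonate adds to the enone β-carbon (future C1) and the ketone methyl (C4) closes onto a malonate ester (C5), forming the carbocycle with both meta oxygens in place. The precursor is (3E,6R)-6-silyloxyheptadec-3-en-2-one; its carbinol is silylated because a free δ-hydroxy enone invites vinylogous retro-aldol cleavage, dehydration and lactonization under alkoxide.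

Key step: step 4

Remark: diones 10–13 are drawn as keto tautomers although largely enolised, ring stereocentres in 9–16 are unassigned mixtures that converge on aromatization, and the configuration of 4 is to be confirmed by MTPA ester analysis before it is carried on.

Step 1
Reactants: 1 dodecanal; 2 allylboronic acid pinacol ester
Product: 4 (4R)-pentadec-1-en-4-ol, via pinacol borate ester 3 (not isolated)
Conditions: (S)-3,3'-bis(2,4,6-triisopropylphenyl)-1,1'-binaphthyl-2,2'-diyl hydrogen phosphate (5 mol%), toluene, −30 °C; aq. NaHCO3 work-up
Reagents that add atoms: none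
Why: Chiral phosphoric acid-catalysed allylboration runs through a closed chair transition state in which the (S)-configured catalyst should expose the Si face of the aldehyde to the allyl group, which sets C4 as R, and the borate ester 3 is hydrolysed on work-up.

Step 2
Reactants: 4 (4R)-pentadec-1-en-4-ol
Product: 5 tert-butyl(dimethyl)[(4R)-pentadec-1-en-4-yloxy]silane
Conditions: TBSCl, imidazole, DMF, rt
Reagents that add atoms: tert-butyldimethylsilyl chloride, CC(C)(C)[Si](C)(C)Cl
Why: Imidazole-promoted silylation of a secondary alcohol is routine, does not touch the stereocentre and masks the hydroxyl for the basic annulation.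

Step 3
Reactants: 5 tert-butyl(dimethyl)[(4R)-pentadec-1-en-4-yloxy]silane; 6 methyl vinyl ketone
Product: 7 (3E,6R)-6-{[tert-butyl(dimethyl)silyl]oxy}heptadec-3-en-2-one
Conditions: RuCl2(H2IMes)(=CH-C6H4-2-OiPr) (second-generation Hoveyda–Grubbs catalyst, 3 mol%), 6 (4 equiv), CH2Cl2, 40 °C
Reagents that add atoms: none
Why: Olefin cross-metathesis of a terminal alkene with an electron-poor vinyl ketone is selective for the cross product and should give the E-enone under thermodynamic control, with the silyl ether and the stereocentre as spectators.

Step 4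
Reactants: 7 (3E,6R)-6-{[tert-butyl(dimethyl)silyl]oxy}heptadec-3-en-2-one; 8 dimethyl malonate
Product: 10 methyl 6-[(2R)-2-{[tert-butyl(dimethyl)silyl]oxy}tridecyl]-2,4-dioxocyclohexane-1-carboxylate, via Michael adduct 9 (not isolated)
Conditions: 8 (1.3 equiv), NaOMe (1.2 equiv), MeOH, 0 °C to rt, then reflux; cold 1 M HCl to pH 3
Reagents that add atoms: none
Why: Sodiomalonate adds reversibly in conjugate fashion to C4 of enone 7 to give adduct 9, whose methyl-ketone enolate attacks one malonate ester and expels methoxide, and deprotonation of the resulting β-dicarbonyl system makes the sequence irreversible. This is the classical Michael–Claisen (Dieckmann-type) annulation by which alk-3-en-2-ones and malonates give 5-alkylcyclohexane-1,3-diones. The ring closes in a 6-(enolendo)-exo-trig attack on the ester carbonyl. The two new ring stereocentres (C1 and C6 of 10) need no control, since C1 is epimerizable and is lost with the ester, C6 becomes an aromatic carbon, and the carbinol centre is remote from every acidic position once addition has occurred. The step needs 1,4- over 1,2-addition, secured by the soft stabilized nucleophile and the reversibility of carbonyl addition, and closure from the methyl side, secured because the other ketone enolate could only form a four-membered ring. Loss of the δ-silyloxy group through a dienolate is held back because malonate in slight excess buffers the medium while the enone is present and conjugate addition removes the vinylogous acidity.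

Step 5
Reactants: 10 methyl 6-[(2R)-2-{[tert-butyl(dimethyl)silyl]oxy}tridecyl]-2,4-dioxocyclohexane-1-carboxylate
Product: 13 5-[(2R)-2-hydroxytridecyl]cyclohexane-1,3-dione, via silyloxy keto acid 11 (not isolated), via silyloxy dione 12 (not isolated)
Conditions: NaOH (4 equiv), H2O/1,4-dioxane, 90 °C; then HCl to pH 1, 80 °C
Reagents that add atoms: none
Why: Saponification of the β-keto ester and acidification give the β-keto acid, which loses CO2 on warming (the classical finish of the cyclohexane-1,3-dione synthesis), and the hot aqueous HCl also cleaves the secondary silyl ether at the Si–O bond, so the carbinol configuration is retained.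

Step 6
Reactants: 13 5-[(2R)-2-hydroxytridecyl]cyclohexane-1,3-dione
Product: 14 5-[(2R)-2-hydroxytridecyl]-3-methoxycyclohex-2-en-1-one
Conditions: MeOH, TsOH·H2O (5 mol%), 3 Å MS, reflux
Reagents that add atoms: methanol, CO
Why: Acid-catalysed enol etherification of a cyclic 1,3-dione by the solvent alcohol (a vinylogous Fischer esterification) should give the vinylogous methyl ester, and because the dione is symmetric only one constitution can form.

Step 7
Reactants: 14 5-[(2R)-2-hydroxytridecyl]-3-methoxycyclohex-2-en-1-one
Product: 15 (2R)-1-(3-methoxy-5-oxocyclohex-3-en-1-yl)tridecan-2-yl acetate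
Conditions: Ac2O, pyridine, 4-(dimethylamino)pyridine (cat.), CH2Cl2, 0 °C to rt
Reagents that add atoms: acetic anhydride, CC(=O)OC(C)=O
Why: Nucleophile-catalysed acylation with acetic anhydride acetylates the only hydroxyl group with retention, at a stage where no phenol is present and the vinylogous ester offers no acylable site.

Step 8
Reactants: 15 (2R)-1-(3-methoxy-5-oxocyclohex-3-en-1-yl)tridecan-2-yl acetate
Product: 17 (2R)-1-(3-hydroxy-5-methoxyphenyl)tridecan-2-yl acetate, via silyl dienol ether 16 (not isolated)
Conditions: TMSOTf, Et3N, CH2Cl2, 0 °C; then Pd(OAc)2 (1.1 equiv), MeCN, rt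
Reagents that add atoms: none
Why: Soft enolization at the α'-methylene gives the 2-silyloxy diene 16 (a regioisomeric dienol ether would converge), and Saegusa–Ito oxidation through a palladium enolate with β-hydride elimination of the hydrogen on the side-chain-bearing ring carbon gives a cross-conjugated dienone that tautomerizes at once to the phenol, under conditions to which the secondary acetate is inert.

Step 9
Reactants: 17 (2R)-1-(3-hydroxy-5-methoxyphenyl)tridecan-2-yl acetate
Product: 18 (2R)-1-(5-methoxy-3,6-dioxocyclohexa-1,4-dien-1-yl)tridecan-2-yl acetate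
Conditions: K2[ON(SO3)2] (2.5 equiv), KH2PO4 buffer (pH 6), acetone/H2O, rt
Reagents that add atoms: dipotassium nitrosodisulfonate K2[ON(SO3)2], [K+].[K+].[O]N(S(=O)(=O)[O-])S(=O)(=O)[O-]
Why: In the Teuber oxidation the nitroxyl radical abstracts the phenolic hydrogen and a second equivalent delivers oxygen to the free para position (C6 of the arene numbering), which should give the 2-methoxy-6-alkyl-1,4-benzoquinone and not an ortho-quinone.

Step 10
Reactants: 18 (2R)-1-(5-methoxy-3,6-dioxocyclohexa-1,4-dien-1-yl)tridecan-2-yl acetate
Product: 19 (2R)-1-(2,5-dihydroxy-3-methoxyphenyl)tridecan-2-yl acetate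
Conditions: Na2S2O4 (excess), EtOAc/H2O, rt, under Ar
Reagents that add atoms: none
Why: Dithionite reduction of the quinone to the hydroquinone proceeds by electron transfer in a two-phase system near neutral pH, which leaves the acetate and the stereocentre untouched; the air-sensitive product is handled under argon.

Compound list
1 | dodecanal | CCCCCCCCCCCC=O | starting material
2 | allylboronic acid pinacol ester (2-allyl-4,4,5,5-tetramethyl-1,3,2-dioxaborolane) | C=CCB1OC(C)(C)C(C)(C)O1 | starting material
3 | 4,4,5,5-tetramethyl-2-[(4R)-pentadec-1-en-4-yloxy]-1,3,2-dioxaborolane | CCCCCCCCCCC[C@H](CC=C)OB1OC(C)(C)C(C)(C)O1 | intermediate (not isolated)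
4 | (4R)-pentadec-1-en-4-ol | CCCCCCCCCCC[C@H](CC=C)O | intermediate
5 | tert-butyl(dimethyl)[(4R)-pentadec-1-en-4-yloxy]silane | CCCCCCCCCCC[C@H](CC=C)O[Si](C)(C)C(C)(C)C | intermediate
6 | methyl vinyl ketone (but-3-en-2-one) | C=CC(C)=O | starting material
7 | (3E,6R)-6-{[tert-butyl(dimethyl)silyl]oxy}heptadec-3-en-2-one | CCCCCCCCCCC[C@H](C/C=C/C(C)=O)O[Si](C)(C)C(C)(C)C | intermediate
8 | dimethyl malonate | COC(=O)CC(=O)OC | starting material
9 | dimethyl 2-[(6R)-6-{[tert-butyl(dimethyl)silyl]oxy}-2-oxoheptadecan-4-yl]propanedioate (C4 epimers) | CCCCCCCCCCC[C@H](CC(CC(C)=O)C(C(=O)OC)C(=O)OC)O[Si](C)(C)C(C)(C)C | intermediate (not isolated)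
10 | methyl 6-[(2R)-2-{[tert-butyl(dimethyl)silyl]oxy}tridecyl]-2,4-dioxocyclohexane-1-carboxylate (ring diastereomers) | CCCCCCCCCCC[C@H](CC1CC(=O)CC(=O)C1C(=O)OC)O[Si](C)(C)C(C)(C)C | intermediate
11 | 6-[(2R)-2-{[tert-butyl(dimethyl)silyl]oxy}tridecyl]-2,4-dioxocyclohexane-1-carboxylic acid | CCCCCCCCCCC[C@H](CC1CC(=O)CC(=O)C1C(=O)O)O[Si](C)(C)C(C)(C)C | intermediate (not isolated)
12 | 5-[(2R)-2-{[tert-butyl(dimethyl)silyl]oxy}tridecyl]cyclohexane-1,3-dione | CCCCCCCCCCC[C@H](CC1CC(=O)CC(=O)C1)O[Si](C)(C)C(C)(C)C | intermediate (not isolated)
13 | 5-[(2R)-2-hydroxytridecyl]cyclohexane-1,3-dione | CCCCCCCCCCC[C@H](CC1CC(=O)CC(=O)C1)O | intermediate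
14 | 5-[(2R)-2-hydroxytridecyl]-3-methoxycyclohex-2-en-1-one (C5 epimers) | CCCCCCCCCCC[C@H](CC1CC(=O)C=C(OC)C1)O | intermediate
15 | (2R)-1-(3-methoxy-5-oxocyclohex-3-en-1-yl)tridecan-2-yl acetate (ring epimers) | CCCCCCCCCCC[C@H](CC1CC(=O)C=C(OC)C1)OC(C)=O | intermediate
16 | (2R)-1-{5-methoxy-3-[(trimethylsilyl)oxy]cyclohexa-2,4-dien-1-yl}tridecan-2-yl acetate | CCCCCCCCCCC[C@H](CC1CC(OC)=CC(O[Si](C)(C)C)=C1)OC(C)=O | intermediate (not isolated)
17 | (2R)-1-(3-hydroxy-5-methoxyphenyl)tridecan-2-yl acetate | CCCCCCCCCCC[C@H](Cc1cc(O)cc(OC)c1)OC(C)=O | intermediate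
18 | (2R)-1-(5-methoxy-3,6-dioxocyclohexa-1,4-dien-1-yl)tridecan-2-yl acetate | CCCCCCCCCCC[C@H](CC1=CC(=O)C=C(OC)C1=O)OC(C)=O | intermediate
19 | (2R)-1-(2,5-dihydroxy-3-methoxyphenyl)tridecan-2-yl acetate | CCCCCCCCCCC[C@H](Cc1cc(O)cc(OC)c1O)OC(C)=O | target

Total step count: 10. Longest linear sequence: 10 steps (1 to 19).

Steps most likely to fail

Step 4. Before conjugate addition is complete, base may remove a γ-hydrogen of the enone, and the dienolate may expel silyloxide or the methyl ketone may condense with itself, so that the annulation ends in mixtures. The fallback sets out from 5 and assembles the same ring from an acceptor that has no acidic methyl ketone and much less acidic γ-hydrogens. Cross-metathesis of 5 with methyl acrylate under the catalyst of step 3 should give methyl (2E,5R)-5-{[tert-butyl(dimethyl)silyl]oxy}hexadec-2-enoate F1. Treatment of this with methyl acetoacetate and NaOMe in refluxing MeOH should give by conjugate addition dimethyl 2-acetyl-3-[(2R)-2-{[tert-butyl(dimethyl)silyl]oxy}tridecyl]pentanedioate F2, which is not isolated. Its methyl ketone then closes onto the chain ester in a Dieckmann-type condensation, and the route is rejoined at 10.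

Step 8. Enol silylation may be incomplete or unselective (competing silylation of the acetate, or hydrolysis of the silyl dienol ether back to the enone before palladation), so that 15 is returned. The fallback sets out from 15 and uses direct palladium-catalysed aerobic dehydrogenation without a silyl intermediate. The conditions are Pd(O2CCF3)2 (5 mol%), 2-(dimethylamino)pyridine, TsOH and O2 (1 atm) in DMSO at 80 °C, where a palladium enolate formed from the ketone itself undergoes β-hydride elimination. It rejoins the route at 17 and forms no compound outside the list (F0).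

Step 1. Facial discrimination of an unbranched aliphatic aldehyde by the catalyst may be insufficient, which would leave 4 with an enantiomeric purity that cannot be raised later. The fallback sets out from 1 and takes the stereocentre from a kinetic resolution. Sulfonium ylide methylenation (Corey–Chaykovsky reaction: Me3S+ I−, NaH, DMSO/THF) should give racemic 2-undecyloxirane F3. Hydrolytic kinetic resolution with the enantiomer of Co(salen)(OAc) that consumes the (S)-epoxide (expected to be the (R,R)-complex; salen = N,N'-bis(3,5-di-tert-butylsalicylidene)cyclohexane-1,2-diaminate; 0.55 equiv H2O) should leave (2R)-2-undecyloxirane F4, the (S)-epoxide being hydrolysed to the diol and separated. Opening at the terminal carbon with CH2=CHMgBr and CuI (cat.) in THF at −30 °C, which does not touch the stereocentre, rejoins the route at 4.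

Further compounds
F1 | step 4 | methyl (2E,5R)-5-{[tert-butyl(dimethyl)silyl]oxy}hexadec-2-enoate | CCCCCCCCCCC[C@H](C/C=C/C(=O)OC)O[Si](C)(C)C(C)(C)C
F2 | step 4 | dimethyl 2-acetyl-3-[(2R)-2-{[tert-butyl(dimethyl)silyl]oxy}tridecyl]pentanedioate | CCCCCCCCCCC[C@H](CC(CC(=O)OC)C(C(C)=O)C(=O)OC)O[Si](C)(C)C(C)(C)C
F0 | step 8 | none | none
F3 | step 1 | 2-undecyloxirane (racemic) | CCCCCCCCCCCC1CO1
F4 | step 1 | (2R)-2-undecyloxirane | CCCCCCCCCCC[C@@H]1CO1
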